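**Plan**

- Cuts: (a) the aryl C7–CH2 bond to C3 of the pyranone (last step, Mannich/methide coupling); (b) the dihydrofuran O1–C2 bond, which in the precursor is the O1–CMe2 bond of a 2,2-dimethylchroman-3-ol; (c) the pyran ring back to an aryl 1,1-dimethylpropargyl ether; (d) the aryl–acyl bond (Friedel–Crafts).
- Forward: phloroglucinol → (R)-acyl ketone → propargyl ether at the OH para to C=O → diacetate → thermal closure to the 2H-chromene (a six-membered ring first) → epoxide → chroman-3-ol → contraction to the dihydrofuran → deacetylation → CH2 link to the pyranone (two steps from pentan-3-one).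
- Enabling feature: C2 of the dihydrofuran ring (O1–C2–C3–C3a–C7a) carries a prop-1-en-2-yl group, so O1 stands β to a carbon that can be a tertiary cation. The same atoms can therefore be held as a pyran ring O1–CMe2–CH(OH)–CH2–aryl, in which O1 shifts from CMe2 to the carbinol carbon through an oxiranium ion and the CMe2 carbon leaves the ring as the isopropenyl carbon.
- Stereochemistry: the acyl α-carbon comes from (R)-2-methylbutanoic acid. C2 comes from a catalyst-controlled (S,S)-Mn(salen) epoxidation (3S,4S), carried as the (3S)-alcohol and inverted in the contraction to (2R).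
- Temporary helpers: two aryl acetates (on in step 3, off in step 8) and the pyran ring itself.

Key step: step 7

Remark: (R)-2-methylbutanoic acid is taken as a purchasable enantiopure acid, and the (S,S)-Mn(salen) catalyst is assumed to give the (3S,4S)-oxide here as it does with other 2,2-dimethyl-2H-chromenes.

**Step 1**
Reactants: 1 phloroglucinol; 2 (2R)-2-methylbutanoic acid
Product: 4 (2R)-2-methyl-1-(2,4,6-trihydroxyphenyl)butan-1-one, via (R)-2-methylbutanoyl chloride 3 (not isolated)
Conditions: (COCl)2, cat. DMF, CH2Cl2, 0 °C to rt; then 1, AlCl3, PhNO2/CH2Cl2, 0 °C to rt; aq. HCl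
Reagents that add atoms: oxalyl chloride, O=C(Cl)C(Cl)=O (chlorine of intermediate 3 only)
Why: Friedel–Crafts C-acylation of the symmetric, very electron-rich triol should stop after one acylation because the chelated aryl ketone deactivates the ring, and base-free chloride formation at low temperature avoids ketene and enol pathways so that the α-stereocentre of 2 is kept.

**Step 2**
Reactants: 4 (2R)-2-methyl-1-(2,4,6-trihydroxyphenyl)butan-1-one; 5 3-chloro-3-methylbut-1-yne
Product: 6 (2R)-1-{2,6-dihydroxy-4-[(2-methylbut-3-yn-2-yl)oxy]phenyl}-2-methylbutan-1-one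
Conditions: DBU, CuCl2·2H2O (cat.), MeCN, 0 °C to rt
Reagents that add atoms: none
Why: Copper-catalysed O-propargylation (through a copper allenylidene) should take place at the most acidic phenoxide, the hydroxyl para to the ketone, since the two ortho hydroxyls are less acidic and engaged with the carbonyl; this fixes the future ring oxygen para to the acyl group.

**Step 3**
Reactants: 6 (2R)-1-{2,6-dihydroxy-4-[(2-methylbut-3-yn-2-yl)oxy]phenyl}-2-methylbutan-1-one
Product: 7 2-[(2R)-2-methylbutanoyl]-5-[(2-methylbut-3-yn-2-yl)oxy]-1,3-phenylene diacetate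
Conditions: Ac2O, pyridine, DMAP (cat.), CH2Cl2, 0 °C to rt
Reagents that add atoms: acetic anhydride, CC(=O)OC(C)=O
Why: Standard DMAP-catalysed O-acetylation caps the two remaining phenols, so that the next step can liberate only one phenol, and the acetates should withstand oxidant, hydrogenolysis and Tf2O and leave by mild methanolysis.

**Step 4**
Reactants: 7 2-[(2R)-2-methylbutanoyl]-5-[(2-methylbut-3-yn-2-yl)oxy]-1,3-phenylene diacetate
Product: 8 2,2-dimethyl-6-[(2R)-2-methylbutanoyl]-2H-chromene-5,7-diyl diacetate
Conditions: o-xylene, 140 °C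
Reagents that add atoms: none
Why: The thermal aryl propargyl ether rearrangement (propargyl Claisen to either of the two equivalent ortho carbons, tautomerisation, 1,5-H shift, oxa-6π electrocyclisation) should give the 2,2-dimethyl-2H-chromene, and the liberated para oxygen is the only phenol able to close the ring.

**Step 5**
Reactants: 8 2,2-dimethyl-6-[(2R)-2-methylbutanoyl]-2H-chromene-5,7-diyl diacetate
Product: 9 (3S,4S)-3,4-epoxy-2,2-dimethyl-6-[(2R)-2-methylbutanoyl]-3,4-dihydro-2H-chromene-5,7-diyl diacetate
Conditions: (S,S)-Jacobsen Mn(salen)Cl (5 mol %), mCPBA, NMO, CH2Cl2, −78 °C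
Reagents that add atoms: mCPBA, O=C(OO)c1cccc(Cl)c1
Why: Jacobsen–Katsuki epoxidation is at its best with cis-disubstituted, aryl-conjugated 2,2-dimethyl-2H-chromenes; the chiral Mn-oxo salen species selects the alkene face (catalyst control, 3S,4S expected with the S,S catalyst) independently of the remote acyl stereocentre, and the anhydrous low-temperature protocol spares the acetates.

**Step 6**
Reactants: 9 (3S,4S)-3,4-epoxy-2,2-dimethyl-6-[(2R)-2-methylbutanoyl]-3,4-dihydro-2H-chromene-5,7-diyl diacetate
Product: 10 (3S)-3-hydroxy-2,2-dimethyl-6-[(2R)-2-methylbutanoyl]-3,4-dihydro-2H-chromene-5,7-diyl diacetate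
Conditions: H2 (1 atm), 10% Pd/C, EtOAc, rt
Reagents that add atoms: none
Why: Catalytic hydrogenolysis of a benzylic epoxide cleaves only the benzylic C4–O bond, so the C3–O bond and its S configuration are untouched, the neutral conditions avoid cationic opening assisted by the peri acetate, and the hindered aryl ketone should not be reduced.

**Step 7**
Reactants: 10 (3S)-3-hydroxy-2,2-dimethyl-6-[(2R)-2-methylbutanoyl]-3,4-dihydro-2H-chromene-5,7-diyl diacetate
Product: 12 (2R)-5-[(2R)-2-methylbutanoyl]-2-(prop-1-en-2-yl)-2,3-dihydro-1-benzofuran-4,6-diyl diacetate, via chroman-3-yl triflate 11 (not isolated)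
Conditions: Tf2O, 2,6-lutidine, CH2Cl2, −78 °C to rt
Reagents that add atoms: trifluoromethanesulfonic anhydride, O=S(=O)(OS(=O)(=O)C(F)(F)F)C(F)(F)F (triflyl group of intermediate 11 only)
Why: O-Triflation gives 11, whose half-chair conformer with a pseudo-equatorial triflate places the ring O1–CMe2 bond antiperiplanar to C3–OTf, so O1 displaces triflate from the rear to form an aryl-bridged oxiranium ion that opens at its tertiary carbon to a 2-(dihydrobenzofuran-2-yl)prop-2-yl cation, from which 2,6-lutidine removes a methyl proton to unveil the isopropenyl group. The closest known reaction type is the 1,2-aryloxy shift with ring contraction of 2,2-dimethylchroman-3-ols and flavan-3-yl sulfonates to 2-substituted 2,3-dihydrobenzofurans. The five-membered ring O1–C2–C3–C3a–C7a is closed by intramolecular SN2 attack of O1 on the carbinol carbon (5-exo-tet, and 3-exo-tet for the transient oxirane), and the six-membered ring is lost when the O1–CMe2 bond breaks, so the pyran ring contracts by the one carbon that becomes the exocyclic isopropenyl carbon. The only stereocentre touched (C3 of the chroman, C2 of the benzofuran) is converted stereospecifically with inversion, (3S) to (2R), the controlling element being the carbinol configuration fixed in step 5. The step needs the oxygen shift to beat E2 to chromene 8, 1,2-methyl shift and aryl (phenonium) participation, and needs proton loss from a methyl group and not from the ring CH; the gem-dimethyl group (tertiary cation), the antiperiplanar ring oxygen, the acetate- and acyl-deactivated arene, the hindered non-nucleophilic base and the low temperature should secure this.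

**Step 8**
Reactants: 12 (2R)-5-[(2R)-2-methylbutanoyl]-2-(prop-1-en-2-yl)-2,3-dihydro-1-benzofuran-4,6-diyl diacetate
Product: 13 (2R)-1-[(2R)-4,6-dihydroxy-2-(prop-1-en-2-yl)-2,3-dihydro-1-benzofuran-5-yl]-2-methylbutan-1-one
Conditions: K2CO3 (cat.), MeOH, 0 °C; AcOH quench
Reagents that add atoms: none
Why: Zemplén-type methanolysis removes aryl acetates quickly through the good phenoxide leaving groups, and the phenoxide formed then shields the ketone from enolisation, so neither stereocentre, the allyl aryl ether nor the alkene should be affected.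

**Step 9**
Reactants: 14 pentan-3-one
Product: 15 (Z)-trimethyl(pent-2-en-3-yloxy)silane
Conditions: TMSOTf, Et3N, CH2Cl2, 0 °C
Reagents that add atoms: trimethylsilyl trifluoromethanesulfonate, C[Si](C)(C)OS(=O)(=O)C(F)(F)F
Why: Soft enolisation and O-silylation (silyl enol ether formation) of a symmetrical ketone can give only one regioisomer, and its alkene geometry is of no consequence for the next step.

**Step 10**
Reactants: 15 (Z)-trimethyl(pent-2-en-3-yloxy)silane; 16 malonyl dichloride
Product: 17 6-ethyl-4-hydroxy-5-methyl-2H-pyran-2-one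
Conditions: Et2O, −78 °C to rt; aqueous work-up
Reagents that add atoms: none
Why: Effenberger pyranone synthesis: C-acylation of the silyl enol ether by malonyl dichloride, O-acylative ring closure of the resulting diketo acid chloride and enolisation should give the 4-hydroxy-2-pyranone with ethyl at C6 and methyl at C5.

**Step 11**
Reactants: 13 (2R)-1-[(2R)-4,6-dihydroxy-2-(prop-1-en-2-yl)-2,3-dihydro-1-benzofuran-5-yl]-2-methylbutan-1-one; 17 6-ethyl-4-hydroxy-5-methyl-2H-pyran-2-one
Product: 20 (2R)-1-[(2R)-7-[(6-ethyl-4-hydroxy-5-methyl-2-oxo-2H-pyran-3-yl)methyl]-4,6-dihydroxy-2-(prop-1-en-2-yl)-2,3-dihydro-1-benzofuran-5-yl]-2-methylbutan-1-one, via Mannich base 18 (not isolated), via 3-methylidenepyrandione 19 (not isolated)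
Conditions: 17, Eschenmoser's salt, CHCl3, rt; then 13, rt to 40 °C
Reagents that add atoms: Eschenmoser's salt (N,N-dimethylmethyleneiminium iodide), C=[N+](C)C.[I-]
Why: Mannich aminomethylation of the pyranone C3 and loss of dimethylamine give the 3-methylidene dione, a vinylogous quinone methide that is trapped in a Friedel–Crafts/Michael alkylation by C7, the only unsubstituted and strongly activated ring carbon of 13 (a coupling known for acylphloroglucinol–pyranone methylene dimers), under near-neutral conditions that leave both stereocentres and the isopropenyl group alone.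

**Compound list**

1 | benzene-1,3,5-triol (phloroglucinol) | Oc1cc(O)cc(O)c1 | starting material
2 | (2R)-2-methylbutanoic acid | CC[C@@H](C)C(=O)O | starting material
3 | (2R)-2-methylbutanoyl chloride | CC[C@@H](C)C(=O)Cl | intermediate
4 | (2R)-2-methyl-1-(2,4,6-trihydroxyphenyl)butan-1-one | CC[C@@H](C)C(=O)c1c(O)cc(O)cc1O | intermediate
5 | 3-chloro-3-methylbut-1-yne | C#CC(C)(C)Cl | starting material
6 | (2R)-1-{2,6-dihydroxy-4-[(2-methylbut-3-yn-2-yl)oxy]phenyl}-2-methylbutan-1-one | CC[C@@H](C)C(=O)c1c(O)cc(OC(C)(C)C#C)cc1O | intermediate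
7 | 2-[(2R)-2-methylbutanoyl]-5-[(2-methylbut-3-yn-2-yl)oxy]-1,3-phenylene diacetate | CC[C@@H](C)C(=O)c1c(OC(C)=O)cc(OC(C)(C)C#C)cc1OC(C)=O | intermediate
8 | 2,2-dimethyl-6-[(2R)-2-methylbutanoyl]-2H-chromene-5,7-diyl diacetate | CC[C@@H](C)C(=O)c1c(OC(C)=O)cc2OC(C)(C)C=Cc2c1OC(C)=O | intermediate
9 | (3S,4S)-3,4-epoxy-2,2-dimethyl-6-[(2R)-2-methylbutanoyl]-3,4-dihydro-2H-chromene-5,7-diyl diacetate | CC[C@@H](C)C(=O)c1c(OC(C)=O)cc2OC(C)(C)[C@H]3O[C@H]3c2c1OC(C)=O | intermediate
10 | (3S)-3-hydroxy-2,2-dimethyl-6-[(2R)-2-methylbutanoyl]-3,4-dihydro-2H-chromene-5,7-diyl diacetate | CC[C@@H](C)C(=O)c1c(OC(C)=O)cc2OC(C)(C)[C@@H](O)Cc2c1OC(C)=O | intermediate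
11 | (3S)-2,2-dimethyl-6-[(2R)-2-methylbutanoyl]-3-(trifluoromethanesulfonyloxy)-3,4-dihydro-2H-chromene-5,7-diyl diacetate | CC[C@@H](C)C(=O)c1c(OC(C)=O)cc2OC(C)(C)[C@@H](OS(=O)(=O)C(F)(F)F)Cc2c1OC(C)=O | intermediate
12 | (2R)-5-[(2R)-2-methylbutanoyl]-2-(prop-1-en-2-yl)-2,3-dihydro-1-benzofuran-4,6-diyl diacetate | C=C(C)[C@H]1Cc2c(OC(C)=O)c(C(=O)[C@H](C)CC)c(OC(C)=O)cc2O1 | intermediate
13 | (2R)-1-[(2R)-4,6-dihydroxy-2-(prop-1-en-2-yl)-2,3-dihydro-1-benzofuran-5-yl]-2-methylbutan-1-one | C=C(C)[C@H]1Cc2c(O)c(C(=O)[C@H](C)CC)c(O)cc2O1 | intermediate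
14 | pentan-3-one | CCC(=O)CC | starting material
15 | (Z)-trimethyl(pent-2-en-3-yloxy)silane | C/C=C(/CC)O[Si](C)(C)C | intermediate
16 | propanedioyl dichloride (malonyl dichloride) | O=C(Cl)CC(Cl)=O | starting material
17 | 6-ethyl-4-hydroxy-5-methyl-2H-pyran-2-one | CCc1oc(=O)cc(O)c1C | intermediate
18 | 3-[(dimethylamino)methyl]-6-ethyl-4-hydroxy-5-methyl-2H-pyran-2-one | CCc1oc(=O)c(CN(C)C)c(O)c1C | intermediate
19 | 6-ethyl-5-methyl-3-methylidene-2H-pyran-2,4(3H)-dione | CCC1=C(C)C(=O)C(=C)C(=O)O1 | intermediate
20 | (2R)-1-[(2R)-7-[(6-ethyl-4-hydroxy-5-methyl-2-oxo-2H-pyran-3-yl)methyl]-4,6-dihydroxy-2-(prop-1-en-2-yl)-2,3-dihydro-1-benzofuran-5-yl]-2-methylbutan-1-one | C=C(C)[C@H]1Cc2c(O)c(C(=O)[C@H](C)CC)c(O)c(Cc3c(O)c(C)c(CC)oc3=O)c2O1 | target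

**Step count and risks**

Total step count: 11. Longest linear sequence: 9 (steps 1 to 8, then step 11); the pyranone branch has 2 steps (9 and 10).

Steps most likely to fail:

Step 7. The tertiary cation may lose the ring proton (giving an enol ether), the ion pair may return to the six-membered ring, or base-induced E2 toward the chromene may compete with the oxygen shift. The fallback sets out from 10 and comes back at 12. It separates cation capture from alkene formation. Chromanol 10 is mesylated (MsCl, Et3N, CH2Cl2, 0 °C) to (3S)-3-(methanesulfonyloxy)-2,2-dimethyl-6-[(2R)-2-methylbutanoyl]-3,4-dihydro-2H-chromene-5,7-diyl diacetate F1. Buffered solvolysis (2,6-lutidine, HFIP–H2O, 50 °C) lets the aryloxy shift run with capture of the cation by water, which should give (2R)-2-(2-hydroxypropan-2-yl)-5-[(2R)-2-methylbutanoyl]-2,3-dihydro-1-benzofuran-4,6-diyl diacetate F2. The tertiary alcohol is then dehydrated with Burgess reagent (benzene, 50 °C), a syn-elimination that is known to give the isopropenyl group from such carbinols, to reach 12.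

Step 5. Face discrimination by the Mn(salen) oxidant may be poor because of the peri acetoxy group next to C4, or the benzylic epoxide may open during isolation. The fallback sets out from 8 and comes back at 10. It moves the stereo-determining event from the alkene to a ketone. Chromene 8 is epoxidised without stereocontrol (mCPBA, NaHCO3, CH2Cl2) to cis-3,4-epoxy-2,2-dimethyl-6-[(2R)-2-methylbutanoyl]-3,4-dihydro-2H-chromene-5,7-diyl diacetate as a mixture of both ring configurations F3. Hydrogenolysis (H2, Pd/C) gives 3-hydroxy-2,2-dimethyl-6-[(2R)-2-methylbutanoyl]-3,4-dihydro-2H-chromene-5,7-diyl diacetate as a C3-epimer mixture F4. Dess–Martin oxidation gives 2,2-dimethyl-6-[(2R)-2-methylbutanoyl]-3-oxo-3,4-dihydro-2H-chromene-5,7-diyl diacetate F5. Corey–Bakshi–Shibata reduction with the (R)-methyl oxazaborolidine and BH3·SMe2 (CMe2 flank as the large group, hindered aryl ketone inert) should then give (3S)-alcohol 10.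

Step 2. C-Alkylation of the phloroglucinol nucleus, or alkylation of a second hydroxyl, may compete with mono-O-alkylation of the para hydroxyl. The fallback sets out from 4 and comes back at 8. It forms the C–C bond first. Condensation of 4 with 3-methylbut-2-enal (ethylenediammonium diacetate cat., toluene, 80 °C; Knoevenagel condensation then oxa-6π electrocyclisation) should give (2R)-1-(5,7-dihydroxy-2,2-dimethyl-2H-chromen-6-yl)-2-methylbutan-1-one F6, which has to be separated from the 8-acyl regioisomer formed through the other oxygen. Acetylation (Ac2O, pyridine, DMAP) then gives 8.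

**Further compounds**

F1 | step 7 | (3S)-3-(methanesulfonyloxy)-2,2-dimethyl-6-[(2R)-2-methylbutanoyl]-3,4-dihydro-2H-chromene-5,7-diyl diacetate | CC[C@@H](C)C(=O)c1c(OC(C)=O)cc2OC(C)(C)[C@@H](OS(C)(=O)=O)Cc2c1OC(C)=O
F2 | step 7 | (2R)-2-(2-hydroxypropan-2-yl)-5-[(2R)-2-methylbutanoyl]-2,3-dihydro-1-benzofuran-4,6-diyl diacetate | CC(C)(O)[C@H]1Cc2c(OC(C)=O)c(C(=O)[C@H](C)CC)c(OC(C)=O)cc2O1
F3 | step 5 | cis-3,4-epoxy-2,2-dimethyl-6-[(2R)-2-methylbutanoyl]-3,4-dihydro-2H-chromene-5,7-diyl diacetate (both ring configurations) | CC[C@@H](C)C(=O)c1c(OC(C)=O)cc2OC(C)(C)C3OC3c2c1OC(C)=O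
F4 | step 5 | 3-hydroxy-2,2-dimethyl-6-[(2R)-2-methylbutanoyl]-3,4-dihydro-2H-chromene-5,7-diyl diacetate (C3-epimer mixture) | CC[C@@H](C)C(=O)c1c(OC(C)=O)cc2OC(C)(C)C(O)Cc2c1OC(C)=O
F5 | step 5 | 2,2-dimethyl-6-[(2R)-2-methylbutanoyl]-3-oxo-3,4-dihydro-2H-chromene-5,7-diyl diacetate | CC[C@@H](C)C(=O)c1c(OC(C)=O)cc2OC(C)(C)C(=O)Cc2c1OC(C)=O
F6 | step 2 | (2R)-1-(5,7-dihydroxy-2,2-dimethyl-2H-chromen-6-yl)-2-methylbutan-1-one | CC[C@@H](C)C(=O)c1c(O)cc2OC(C)(C)C=Cc2c1O
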